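The earlier runs and the new flask are simulated for an exercise, and the scatter is random.

The easy step comes first: we take the main step by itself, electrophile plus nucleophile to product, which with nucleophile in excess, as in Saturday's run, takes the fraction of electrophile left towards zero, and we hold that against the runs so far.

common to all: electrophile 0.10 M

|  | nucleophile | remark | time |
|---|---|---|---|
| Saturday's | 0.17 M | run made earlier |  |
| Friday's | 0.56 M | run made earlier |  |
| teal | 0.120 M |  | 30 min |
| ochre | 0.240 M |  | 30 min |
| blue | 0.480 M |  | 30 min |

- Saturday's (time / min: electrophile / %, product / %): 5.00: 64.9, 35.4; 10.0: 62.4, 37.4; 15.0: 60.0, 38.7; 20.0: 59.6, 41.1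
- Friday's (time / min: electrophile / %, product / %): 2.50: 52.9, 47.1; 8.00: 47.6, 53.3; 15.0: 43.4, 56.3; 20.0: 42.1, 57.8

(scatter of a reading: 0.5 percentage points)

- part of the electrophile that has reacted at the end, teal
- part of the electrophile that has reacted at the end, ochre
- part of the electrophile that has reacted at the end, blue
- what raising the concentration of nucleophile from its lowest to its highest value here does to the part of the electrophile that has reacted (changes below 5 percentage points count as none) (no change / it falls / it rises)

- the numbers in the tables scatter with a standard deviation of 0.5 percentage points

After a fast start Saturday's run still holds 59.6% of its electrophile at 20.0 min and Friday's holds 42.1%, so the main step by itself does not describe them. We add its way back, but an equilibrium constant read from the last readings comes to 5.35 M⁻¹ on Saturday's run and 2.73 M⁻¹ on Friday's, so Saturday's reading is twice Friday's and that fails too.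

We therefore add, as our own guess, a loss of nucleophile that is second order in itself and competes with the main step. Dividing one rate by the other removes time, so, at equal time and with that loss taking the larger part of the nucleophile, −ln(fraction of electrophile left) should climb in a straight line with ln(nucleophile charge). The last readings of the two runs, both at 20.0 min, give 0.292, which we call the competition slope, a selectivity factor of sorts: the gain in −ln(fraction left) per unit of ln(charge) at equal time.

Last we add the slow creep after the fast start. Saturday's readings from 10.0 min to 20.0 min give 0.00459 min⁻¹, which carried on to 30 min puts −ln(fraction left) at 0.563 for Saturday's charge. Moving along the slope, which we assume unchanged at 30 min, we expect 37.0% reacted in teal, 48.5% in ochre and 57.9% in blue.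

The forecast says 38% (32% to 42%), 48% (44% to 51%) and 58% (55% to 61%), and that the part reacted: it rises. Of the stalling it writes “Something else is slowing the reaction”. At teal our figure stands lower than its figure.

The flasks give 38.3%, 49.1% and 59.0%, so the part reacted: it rises, by 21 points.

    electrophile + nucleophile → acid set free + product (k = 0.200 M⁻¹ s⁻¹)
    nucleophile + acid set free ⇌ protonated nucleophile, settled at all times (K = 2400 M⁻¹)
    2 nucleophile → homo dimer (k = 0.490 M⁻¹ s⁻¹)
    nucleophile ⇌ dormant form (K = 1.60, k = 0.00290 s⁻¹)

In ochre at 30.0 min, unbound nucleophile stands at 0.153% of its charge against 50.9% of the electrophile, beside 0.0833 M of homo dimer. Starting from ochre's result and moving along the competition slope to 0.60 M of nucleophile at the same time, we reckon 61.0% reacted. That neighbouring flask, with 6.00 equiv of nucleophile, gives 61.9%, and it ends with 38% of its electrophile and 0.089% of its nucleophile unbound.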